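The runs were computed with constants of no real substance, noise included.

A closed flask cannot keep a product excess through a plain kinetic resolution run to full conversion: each hand of a racemate ends wholly as its own product, and the two products stand equal.

common to all: gas 21 mM (held)
- ochre: left-handed substrate 0.15 M; right-handed substrate 0.15 M; run made earlier
- green: left-handed substrate 0.22 M; right-handed substrate 0.22 M; run made earlier
- east: left-handed substrate 0.30 M; right-handed substrate 0.30 M; time 2.5 h
- north: left-handed substrate 0.30 M; right-handed substrate 0.30 M; time 8.0 h

| run | time / min | left-handed product / % | right-handed product / % |
|---|---|---|---|
| ochre | 8.00 | 1.1 | 0.9 |
| ochre | 25.0 | 5.5 | 1.7 |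
| ochre | 40.0 | 9.1 | 3.2 |
| ochre | 60.0 | 15.2 | 5.5 |
| ochre | 90.0 | 20.6 | 6.8 |
| green | 8.00 | 0.3 | 0 |
| green | 15.0 | 2.8 | 1.1 |
| green | 25.0 | 5.3 | 1.8 |
| green | 50.0 | 9.9 | 3.0 |
| green | 90.0 | 17.5 | 5.7 |

(standard deviation of a reading: 0.5 percentage points)

- partner is single-handed; left-handed substrate and right-handed substrate are mirror images of each other, charged as a racemate, each of them at the stated concentration
- at the start none of the gas is in solution
- an excess is the difference of the two amounts in percent of their sum
- an excess is below zero if the other one leads
- the handed part of partner does not stay in what it makes, so the products of the two hands are mirror images too

1. which of the two ends with the higher excess of left-handed product over right-handed product in the product ("neither" if they lie within 2 percentage points) (east / north / neither)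
2. excess of left-handed product over right-handed product in the product at the end, east
3. excess of left-handed product over right-handed product in the product at the end, north

What stays constant in such a resolution is the ratio of the two pseudo-first-order losses, however [partner] moves meanwhile. With each product counted as the loss of its own hand, the last ochre reading gives 3.63 for the apparent selectivity factor: the logarithm of the fraction of left-handed substrate remaining, over the same logarithm for right-handed substrate. The last green reading gives 3.56, close to it, so the factor can be frozen across these charges.

But the loss itself cannot be frozen. Counted the same way, left-handed substrate is lost, on average up to the last reading, at 0.354 /h in ochre and at 0.287 /h in green, so the readings put the fuller flask lower. Taking the inverse of this constant as a straight line in the charge gives 0.236 /h at 0.30 M of each hand. Held over time and joined to the factor, that gives an excess of 49.7 % in east and 35.3 % in north, lower than in east.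

One objection stands: the readings never show the substrates, so a passage of one hand into the other cannot be computed away, and north runs longer. This reckoning therefore commits to east, with north the less certain number.

The forecast names east, with 46 % for east and 25 % for north, lower than the north value above, and holds that “this looks like an ordinary kinetic resolution”.

The flask gives east, with 46.8 % in east and 38.5 % in north.

    partner + right-handed substrate → right-handed product (k = 0.00404 /M/s)
    partner → decomposed reagent (k = 4.75 × 10⁻⁴ /s)
    gas ⇌ partner, rate k3*(csat - [partner]) (kL = 0.00171 /s)
    partner + left-handed substrate → left-handed product (k = 0.0130 /M/s)
    partner ⇌ dormant form (K = 5.90, k = 2.48 × 10⁻⁴ /s)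
    left-handed substrate ⇌ right-handed substrate (k = 5.47 × 10⁻⁵ /s)

Reckoned from the substrate actually remaining, the apparent selectivity factor at the end of east is 2.08, below the 3.63 read from the ochre products, and in the same flask as east read at 4.0 h it is lower again, 1.82. In east at 2.50 h, with [partner] at 0.00646 M, right-handed substrate passes to right-handed product with a first-order constant of 0.0939 /h, but into left-handed substrate, in a step running both ways with equal constants, faster, at 0.197 /h.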